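**Retrosynthetic overview**
1. The target is the meso, all-cis 2,5-diaryl-3,4-bis(hydroxymethyl)oxolane. The two CH2OH groups are traced back to a cis-fused cyclic anhydride (hydride reduction) and the two phenols to benzyl ethers.
2. Key disconnection: bonds C2–C3 and C4–C5 of the oxolane. C3–C4 leaves as maleic anhydride, and the remaining C2–O–C5 unit is the ring of a 2,3-diaryloxirane, so the oxolane is made by two-carbon ring expansion (formal insertion of an alkene into the oxirane C–C bond via a carbonyl ylide).
3. Enabling feature: the oxirane C2–C3 bond is strained, benzylic on both sides to electron-rich trialkoxyphenyl rings, and flanked by the lone pairs of the ring oxygen. One-electron oxidation therefore breaks exactly this bond, the oxygen stabilises the 1,3-dipole, and cis- and trans-oxiranes converge on one W-shaped ylide.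
4. The oxirane comes from the symmetric stilbene (epoxidation), and the stilbene from two molecules of O-benzylsyringaldehyde (McMurry coupling).
5. Ring order: aryl rings purchased; oxirane in step 3; oxolane plus temporary anhydride ring in step 4; anhydride ring opened in step 5.

Key step: step 4

Remark: with identical aryl groups, the descriptors encoded in the SMILES (2S,3S,4R,5R) describe the achiral all-cis meso isomer. Only relative configuration has to be controlled; chiral intermediates are racemates and their SMILES show one enantiomer.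

**Step 1**
Reactants: 1 syringaldehyde (4-hydroxy-3,5-dimethoxybenzaldehyde)
Product: 2 4-(benzyloxy)-3,5-dimethoxybenzaldehyde
Conditions: BnBr, K2CO3, DMF, 60 °C
Reagents that add atoms: benzyl bromide BrCc1ccccc1
Why: Williamson ether synthesis, in which the acidic para-formyl phenoxide displaces bromide (SN2) and the oxidisable phenol is masked as an ether that should survive low-valent titanium, dioxirane, photoredox and hydride conditions; no stereocentre is formed.

**Step 2**
Reactants: 2 4-(benzyloxy)-3,5-dimethoxybenzaldehyde (two molecules)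
Product: 3 (E)-1,2-bis[4-(benzyloxy)-3,5-dimethoxyphenyl]ethene
Conditions: TiCl4, Zn, THF, 0 °C to reflux
Reagents that add atoms: none
Why: McMurry coupling, in which low-valent titanium couples two aldehyde carbonyl groups reductively and removes both oxygen atoms; aromatic aldehydes give mainly the E-alkene, and any Z isomer is harmless because this geometry is erased in step 4.

**Step 3**
Reactants: 3 (E)-1,2-bis[4-(benzyloxy)-3,5-dimethoxyphenyl]ethene
Product: 4 (2R*,3R*)-2,3-bis[4-(benzyloxy)-3,5-dimethoxyphenyl]oxirane (racemic trans-oxirane)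
Conditions: dimethyldioxirane (acetone solution), CH2Cl2, 0 °C
Reagents that add atoms: dimethyldioxirane CC1(C)OO1
Why: Dioxirane epoxidation, a concerted and stereospecific syn oxygen transfer to the electron-rich alkene, gives the trans-oxirane under neutral acid-free conditions that spare the product from Meinwald rearrangement.

**Step 4**
Reactants: 4 (2R*,3R*)-2,3-bis[4-(benzyloxy)-3,5-dimethoxyphenyl]oxirane; 5 maleic anhydride
Product: 8 (3aR,4S,6R,6aS)-4,6-bis[4-(benzyloxy)-3,5-dimethoxyphenyl]tetrahydro-1H,3H-furo[3,4-c]furan-1,3-dione, via ring-opened oxirane radical cation 6 (not isolated), via W-shaped carbonyl ylide 7 (not isolated)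
Conditions: 5 (3 equiv), 4-mesityl-2,6-di-p-tolylpyrylium tetrafluoroborate (5 mol %), dry degassed CH2Cl2/MeCN, 4 Å MS, Ar, blue LEDs (455 nm), rt, stopped at full conversion
Reagents that add atoms: none
Why: The excited pyrylium salt takes one electron from an aryl ring of 4, the strained doubly benzylic oxirane C2–C3 bond breaks to give 6, and back electron transfer from the pyranyl radical regenerates the catalyst and delivers carbonyl ylide 7, which relaxes to its least crowded exo,exo (W) geometry whichever oxirane diastereomer it came from. Ylide 7 then adds suprafacially across the C=C bond of 5 in a concerted 1,3-dipolar cycloaddition controlled by HOMO(dipole)–LUMO(dipolarophile) overlap, so two carbon atoms are inserted into the former C–C bond and the three-membered ring becomes the five-membered oxolane; the closest known reaction type is the electron-transfer-sensitised (photoredox) carbonyl ylide (3+2) cycloaddition of 2,3-diaryloxiranes with electron-poor alkenes. The oxolane is the only ring closed, by intermolecular (3+2) cycloaddition with both C–C bonds formed at once, and the bicyclic furo[3,4-c]furan frame results because the anhydride ring of 5 is carried along intact. C4 and C6 (the two ArCH centres) are set cis to each other by the W geometry of 7, C3a and C6a are set cis by the Z geometry locked in the ring of 5, and the relation between the two pairs is set by the endo approach, which places the outside aryl groups on the same face as the carbonyl groups. The step needs endo selectivity, which should be secured in an early transition state by secondary orbital overlap, by donor–acceptor stacking of the electron-rich aryl rings on the electron-poor anhydride and by attraction between the anhydride oxygen and the oxonium centre, the same factors (Alder endo rule) that lead (E,E)-1,4-diarylbutadienes to all-cis adducts with 5. Because 5 is cyclic it cannot isomerise to a fumarate-type partner under irradiation, and the cis-fused product cannot epimerise at C3a or C6a without passing through a strained trans-fused bicycle.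

**Step 5**
Reactants: 8 (3aR,4S,6R,6aS)-4,6-bis[4-(benzyloxy)-3,5-dimethoxyphenyl]tetrahydro-1H,3H-furo[3,4-c]furan-1,3-dione
Product: 9 {(2S,3S,4R,5R)-2,5-bis[4-(benzyloxy)-3,5-dimethoxyphenyl]oxolane-3,4-diyl}dimethanol (meso all-cis)
Conditions: LiAlH4, THF, 0 °C to rt; quench with Na2SO4·10H2O, no acid
Reagents that add atoms: none
Why: Hydride reduction of a cyclic anhydride through to the 1,4-diol leaves the four stereocentres untouched because hydride addition outruns enolisation, and the aryl benzyl ethers and the oxolane are inert to LiAlH4.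

**Step 6**
Reactants: 9 {(2S,3S,4R,5R)-2,5-bis[4-(benzyloxy)-3,5-dimethoxyphenyl]oxolane-3,4-diyl}dimethanol
Product: 10 [(2S,3S,4R,5R)-2,5-bis(4-hydroxy-3,5-dimethoxyphenyl)oxolane-3,4-diyl]dimethanol (meso all-cis, target)
Conditions: H2 (1 atm), 10% Pd/C, EtOAc/MeOH, rt, stopped at full conversion
Reagents that add atoms: none
Why: Catalytic hydrogenolysis of the two unhindered O-benzyl groups should be much faster under neutral conditions than cleavage of the secondary, shielded ring C–O bonds, so the phenols are released without acid or base and the all-cis array is not epimerised.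

**Compound list**
1 | syringaldehyde | COc1cc(C=O)cc(OC)c1O | starting material
2 | 4-(benzyloxy)-3,5-dimethoxybenzaldehyde | COc1cc(C=O)cc(OC)c1OCc1ccccc1 | intermediate
3 | (E)-1,2-bis[4-(benzyloxy)-3,5-dimethoxyphenyl]ethene | COc1cc(/C=C/c2cc(OC)c(OCc3ccccc3)c(OC)c2)cc(OC)c1OCc1ccccc1 | intermediate
4 | (2R*,3R*)-2,3-bis[4-(benzyloxy)-3,5-dimethoxyphenyl]oxirane (racemic trans) | COc1cc([C@H]2O[C@@H]2c3cc(OC)c(OCc4ccccc4)c(OC)c3)cc(OC)c1OCc1ccccc1 | intermediate
5 | maleic anhydride | O=C1C=CC(=O)O1 | starting material
6 | ring-opened oxirane radical cation, ArCH(radical)–O(+)=CHAr (not isolated) | COc1cc([CH][O+]=Cc2cc(OC)c(OCc3ccccc3)c(OC)c2)cc(OC)c1OCc1ccccc1 | intermediate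
7 | W-shaped (exo,exo) bis[4-(benzyloxy)-3,5-dimethoxyphenyl] carbonyl ylide (not isolated) | COc1cc(/C=[O+]/[CH-]c2cc(OC)c(OCc3ccccc3)c(OC)c2)cc(OC)c1OCc1ccccc1 | intermediate
8 | (3aR,4S,6R,6aS)-4,6-bis[4-(benzyloxy)-3,5-dimethoxyphenyl]tetrahydro-1H,3H-furo[3,4-c]furan-1,3-dione (meso all-cis endo adduct) | COc1cc([C@H]2O[C@@H](c3cc(OC)c(OCc4ccccc4)c(OC)c3)[C@@H](C(=O)O5)[C@H]2C5=O)cc(OC)c1OCc1ccccc1 | intermediate
9 | {(2S,3S,4R,5R)-2,5-bis[4-(benzyloxy)-3,5-dimethoxyphenyl]oxolane-3,4-diyl}dimethanol (meso all-cis) | COc1cc([C@H]2O[C@@H](c3cc(OC)c(OCc4ccccc4)c(OC)c3)[C@@H](CO)[C@H]2CO)cc(OC)c1OCc1ccccc1 | intermediate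
10 | [(2S,3S,4R,5R)-2,5-bis(4-hydroxy-3,5-dimethoxyphenyl)oxolane-3,4-diyl]dimethanol (meso all-cis) | COc1cc([C@H]2O[C@@H](c3cc(OC)c(O)c(OC)c3)[C@@H](CO)[C@H]2CO)cc(OC)c1O | target

Total step count: 6. Longest linear sequence: 6 (steps 1 to 6).

**Steps most likely to fail**

Step 4. The cycloaddition may show poor endo/exo selectivity. The adduct, which still carries oxidisable aryl rings, may also be re-oxidised on prolonged irradiation, with erosion of the benzylic configuration.
- The fallback sets out from 4 and removes the endo/exo question. The same ylide generation is run with dimethyl acetylenedicarboxylate in place of 5.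
- The W-shaped ylide 7 should then give dimethyl cis-2,5-bis[4-(benzyloxy)-3,5-dimethoxyphenyl]-2,5-dihydrofuran-3,4-dicarboxylate F1.
- Hydrogenation over Pd/C (H2, EtOAc) should deliver both hydrogen atoms to the face opposite the two aryl groups and remove the benzyl groups in the same operation. This gives dimethyl (2S,3R,4S,5R)-2,5-bis(4-hydroxy-3,5-dimethoxyphenyl)oxolane-3,4-dicarboxylate F2.
- LiAlH4 reduction of both esters comes back to the route at 10.

Step 3. The electron-rich diaryloxirane may suffer ring opening or Meinwald rearrangement during oxidation or on silica, and the trialkoxyaryl rings may be over-oxidised.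
- The fallback sets out from 2, bypasses steps 2 and 3, and builds the oxirane under basic, non-oxidising conditions.
- NaBH4 in MeOH gives [4-(benzyloxy)-3,5-dimethoxyphenyl]methanol F3.
- Tetrahydrothiophene and HBF4·OEt2 convert it into 1-[4-(benzyloxy)-3,5-dimethoxybenzyl]tetrahydrothiophenium tetrafluoroborate F4.
- Deprotonation with KOH in MeCN in the presence of a second equivalent of 2 (sulfur ylide epoxidation of the Corey–Chaykovsky type) comes back to the route at 4. A cis/trans mixture is acceptable because step 4 is stereoconvergent.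

Step 6. Hydrogenolysis may run on into the strained benzylic ring C–O bonds. Traces of acid on the catalyst may also cause benzylic epimerisation or rearrangement towards a furofuran skeleton.
- The fallback sets out from 1 and removes the hydrogenolysis from the plan by a change of protecting group.
- McMurry coupling of unprotected 1 (TiCl4, Zn, THF, extra reagent for the phenols) gives (E)-4,4'-(ethene-1,2-diyl)bis(2,6-dimethoxyphenol) F5.
- Pivaloyl chloride, Et3N and DMAP give (E)-ethene-1,2-diylbis(2,6-dimethoxy-4,1-phenylene) bis(2,2-dimethylpropanoate) F6.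
- Dimethyldioxirane gives the racemic trans-oxirane-2,3-diylbis(2,6-dimethoxy-4,1-phenylene) bis(2,2-dimethylpropanoate) F7.
- The conditions of step 4 with 5 give the all-cis (3aR,4S,6R,6aS)-1,3-dioxotetrahydro-1H,3H-furo[3,4-c]furan-4,6-diylbis(2,6-dimethoxy-4,1-phenylene) bis(2,2-dimethylpropanoate) F8.
- One LiAlH4 reduction then opens the anhydride and cleaves both aryl esters, followed by a buffered near-neutral work-up, and comes back to the route at 10.

**Further compounds**
F1 | step 4 | dimethyl cis-2,5-bis[4-(benzyloxy)-3,5-dimethoxyphenyl]-2,5-dihydrofuran-3,4-dicarboxylate | COc1cc([C@H]2O[C@@H](c3cc(OC)c(OCc4ccccc4)c(OC)c3)C(C(=O)OC)=C2C(=O)OC)cc(OC)c1OCc1ccccc1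
F2 | step 4 | dimethyl (2S,3R,4S,5R)-2,5-bis(4-hydroxy-3,5-dimethoxyphenyl)oxolane-3,4-dicarboxylate | COc1cc([C@H]2O[C@@H](c3cc(OC)c(O)c(OC)c3)[C@@H](C(=O)OC)[C@H]2C(=O)OC)cc(OC)c1O
F3 | step 3 | [4-(benzyloxy)-3,5-dimethoxyphenyl]methanol | COc1cc(CO)cc(OC)c1OCc1ccccc1
F4 | step 3 | 1-[4-(benzyloxy)-3,5-dimethoxybenzyl]tetrahydrothiophenium tetrafluoroborate | COc1cc(C[S+]2CCCC2)cc(OC)c1OCc1ccccc1.F[B-](F)(F)F
F5 | step 6 | (E)-4,4'-(ethene-1,2-diyl)bis(2,6-dimethoxyphenol) | COc1cc(/C=C/c2cc(OC)c(O)c(OC)c2)cc(OC)c1O
F6 | step 6 | (E)-ethene-1,2-diylbis(2,6-dimethoxy-4,1-phenylene) bis(2,2-dimethylpropanoate) | COc1cc(/C=C/c2cc(OC)c(OC(=O)C(C)(C)C)c(OC)c2)cc(OC)c1OC(=O)C(C)(C)C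
F7 | step 6 | racemic trans-oxirane-2,3-diylbis(2,6-dimethoxy-4,1-phenylene) bis(2,2-dimethylpropanoate) | COc1cc([C@H]2O[C@@H]2c3cc(OC)c(OC(=O)C(C)(C)C)c(OC)c3)cc(OC)c1OC(=O)C(C)(C)C
F8 | step 6 | (3aR,4S,6R,6aS)-1,3-dioxotetrahydro-1H,3H-furo[3,4-c]furan-4,6-diylbis(2,6-dimethoxy-4,1-phenylene) bis(2,2-dimethylpropanoate) | COc1cc([C@H]2O[C@@H](c3cc(OC)c(OC(=O)C(C)(C)C)c(OC)c3)[C@@H](C(=O)O5)[C@H]2C5=O)cc(OC)c1OC(=O)C(C)(C)C
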